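All constants are made up; what happens was integrated by code.

The easy mistake with a reversible step is to take its speed for its yield.

| flask | starting material | coupling partner | remark | time |
|---|---|---|---|---|
| Thursday's | 18 mM | 1.10 equiv | one stirred flow tank at steady state, fed with the mixture as stated, mean residence time 20 min |  |
| Sunday's | 18 mM (fed, over 10.0 min) | 1.10 equiv | all but starting material at the start; starting material goes in evenly over 10.0 min, the run ends at 20 min | 20 min |
| Tuesday's | 18 mM | 1.10 equiv | everything together in a closed stirred flask, run for 20 min | 20 min |
| Wednesday's | 18 mM | 1.10 equiv (fed, over 10.0 min) | a stirred flask in which coupling partner is dosed at a steady rate over 10.0 min without added volume, worked up at 20 min | 20 min |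
    starting material + coupling partner ⇌ isomer of the product (K1 = 2100 M⁻¹, k1 = 0.0097 M⁻¹ s⁻¹)
    starting material + coupling partner ⇌ target (K2 = 120 M⁻¹, k2 = 0.23 M⁻¹ s⁻¹)
    2 coupling partner → homo dimer (k3 = 0.018 M⁻¹ s⁻¹)
- a doubled species enters its step squared and goes two at a time
- the stated concentrations are those of everything mixed, before any reaction; amounts are the same in each set-up
- the feed brings no volume worth counting
- run time (Sunday's): 20 min
- the set-up with the highest amount of target at the outlet or at the end, in percent of the starting material put in ("none" if the first two lie within 2 percentage points) (Thursday's / Sunday's / Tuesday's / Wednesday's / none)
- amount of target at the outlet or at the end, in percent of the starting material put in, Thursday's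
- amount of target at the outlet or at the end, in percent of the starting material put in, Sunday's
- amount of target at the outlet or at the end, in percent of the starting material put in, Tuesday's
- amount of target at the outlet or at the end, in percent of the starting material put in, Wednesday's

I compared two times. The first was the half-life of starting material, the limiting reagent by charge, on its forward way to target with the coupling partner as charged (19.8 mM): 2.54 min. That step also runs back, so by itself it stops at a balance, with target at 9.81 mM and free partner at 9.99 mM.

I then replaced the falling curve of free partner by that flat level. The second time was the partner's life at balance, its first half-life by the dimer step at this level, 46.4 min. This is longer than the first time, so I let target follow a balance that sinks as partner leaves.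

In Tuesday's flask, 20 min at that level costs 4.31 mM of partner. I set the isomer aside and struck that loss from the charge, and the balance gave 46.2%. In Wednesday's flask, I took free partner as a ramp from nothing up to that level during dosing, so the mean of its square is a third of the level's square. The loss became 2.87 mM, which gave 49.2%.

The forecast named Wednesday's as best, with 39.4% for Thursday's, 42.5% for Sunday's, 44.4% for Tuesday's and 48.8% for Wednesday's, on the ground that “Dosing the partner keeps its concentration low and limits dimer”. For Tuesday's its figure lay below mine.

The simulation gave 39.4% for Thursday's, 41.5% for Sunday's, 44.3% for Tuesday's and 47.1% for Wednesday's, so Wednesday's came first. In Tuesday's flask, the half-life of starting material by step 2 alone, its forward rate only with the way back not counted, was 2.5 min. The coupling partner's life at balance, as I had reckoned it, was 46.4 min, longer than that. In Wednesday's flask, free partner peaked at a reading of 11.0 mM against my level of 9.99 mM, and a run to 200 min spans 4.31 such lives, at the end of which target stood at 16.2%.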